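(All runs are calculated on assumed constants, noise included.)

Begin with the easy step and read the last rows of the ochre run, which is the very flask asked about: L reads 0% of the charge at 300 min, and G, after a reading of 85% at 40.0 min, reads 68% at 180 min and 68% at 300 min.

common to all: D 2.2 µM

| flask | L | temperature | remark | time |
|---|---|---|---|---|
| ochre | 11 mM | 5 °C | the very flask that is asked about, followed so far |  |
| amber | 5.5 mM | 11 °C | run made earlier |  |
| flask | 11 mM | 5 °C |  | 6.0 h |

| run | time / min | G / % | L / % |
|---|---|---|---|
| ochre | 25.0 | 83 | 4 |
| ochre | 40.0 | 85 | 4 |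
| ochre | 60.0 | 82 | 0 |
| ochre | 120 | 71 | 0 |
| ochre | 180 | 68 | 1 |
| ochre | 300 | 68 | 0 |
| amber | 1.00 | 17 | 79 |
| amber | 3.00 | 48 | 48 |
| amber | 6.00 | 75 | 21 |
| amber | 8.00 | 81 | 14 |
| amber | 12.0 | 90 | 4 |
| amber | 15.0 | 86 | 1 |

(scatter of a reading: 1.5 percentage points)

- Sunday's: at 6.0 h raise the temperature by 25 K, then wait 12 h
- Wednesday's: at 6.0 h take out 90% of the G then present, then wait 12 h
- Friday's: at 6.0 h add D, 100% of the amount charged, then wait 12 h
- Thursday's: change nothing and wait 12 h more

1. G, in percent of the L first charged, at 6.0 h
2. which option adds most G ("none" when 2 percentage points or less is all one gets) (Sunday's / Wednesday's / Friday's / Thursday's / none)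
3. G present, with what was taken out counted in, in percent of the L first charged, after Wednesday's
4. G present, with what was taken out counted in, in percent of the L first charged, after Friday's

- G that was removed still counts
- additions bring no volume worth counting

Take the mean of those two flat readings, 68.0%, as the standing share, the fraction of the pool of G and X that stands as G once L reads 0%, and treat X as a form that G turns into and back from, so that the end of this flask is, on this reckoning, under thermodynamic control. Expect G in this flask at 6.0 h to stand at that share, and expect Thursday's and Friday's to leave it there, since L reads 0% against G at 68% and, on this reckoning, more D speeds the return to the same share without moving it. Wednesday's is different: take out 90% of G and 61.2% of the charge is safe outside, leaving 38.8% in the pool, which on this reckoning returns to the share and yields 26.4% as G, so the total comes to 87.6%, a gain of 20 percentage points. Leave Sunday's unreckoned, for the warmer amber run stops at 15.0 min with G still reading 86%, above the share, and choose Wednesday's.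

The forecast says 68% now, Wednesday's as the choice, 87% after it, a little under my figure, and 68% after Friday's, and of the flat stretch it says “Amber shows no rate decay, so I favour equilibrium”.

The flask gives 69.5% at 6.0 h, Wednesday's as the choice with 88.5% after it, and 69.4% after Friday's.

    D → E (k = 7.75 × 10⁻⁴ min⁻¹, Ea = 192 kJ mol⁻¹)
    L + D → G + D, rate k2*[L]*[D]/(1 + ([L]/Km2) + ([G]/Kp2)) (0.343 mM, 0.573 mM, k = 23500 M⁻¹ s⁻¹, Ea = 15.0 kJ mol⁻¹)
    L + D → Q (k = 2.00 M⁻¹ min⁻¹, Ea = 47.0 kJ mol⁻¹)
    G + D ⇌ X + D, rate k4*[D]*[G] forward; the back reaction follows from the equilibrium constant (K = 0.440, k = 3790 M⁻¹ min⁻¹, Ea = 44.0 kJ mol⁻¹, ΔH = −14.0 kJ mol⁻¹)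
    (constants at 5 °C)

At 360 min this flask holds G at 69.5% and X at 30.5%, with 61.6% of the catalyst still D, and the forward half-life of G, 83 min, is short against 6.0 h. Put the share to a neighbour flask charged with 27 mM of L: its G and X together, times 68.0%, come to 58.3%, yet at 360 min its G stands higher, at 74.1%, with D down to 0.717% of the catalyst charged.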